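**Retrosynthetic overview**
1. Target ⇐ C-15 alcohol oxidation, hydrogenation/debenzylation, O-acetylation, methyl addition to a C-8 ketone and C-11 deoxygenation of aldol adduct 17.
2. 17 ⇐ intermolecular Mukaiyama aldol (C-9–C-11 bond) between the bicyclic silyl enol ether 12 and aldehyde 16, which comes from methyl hydrogen (R)-3-methylglutarate and carries C-13.
3. 12 ⇐ ring-closing metathesis (ring A, formed second) of 11 ⇐ Me2CuLi/TMSCl addition to enone 10, which sets the C-10 quaternary centre cis to H-5 and gives the C-8/C-9 enolate regiospecifically.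
4. 10 ⇐ conjugate allylation and re-oxidation of cyclohexenone 6 (ring B, formed first) ⇐ enamine-catalysed Michael addition of aldehyde 2 to methyl vinyl ketone, then aldol condensation; this sets C-5.

Assumption: the SMILES is taken literally; it encodes a cis-fused decalin (5β-H, 10β-Me; 5R,8R,9R,10S,13S), i.e. the C-5 epimer of labdanolic acid acetate, and the route is built for that.

Convention: labdane numbering is used (C-1 to C-10 ring carbons, C-11 to C-15 side chain, C-16 = 13-Me, C-17 = 8-Me, C-20 = 10-Me), also for the corresponding carbons of monocyclic precursors; β is the face of the 10-methyl group. The stereochemical arguments in steps 2, 6, 11 and 14 are reasoned from established models and conformational analysis, not from a precedent on this exact system.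

**Step 1**
Reactants: 1 methyl 3,3-dimethylpent-4-enoate
Product: 2 3,3-dimethylpent-4-enal
Conditions: DIBAL-H (1.1 equiv), CH2Cl2, −78 °C; aq. Rochelle salt
Reagents that add atoms: none
Why: Partial ester reduction; at −78 °C the aluminium hemiacetal survives until work-up and then releases the aldehyde.

**Step 2**
Reactants: 2 3,3-dimethylpent-4-enal; 3 but-3-en-2-one
Product: 4 (2R)-2-(2-methylbut-3-en-2-yl)-5-oxohexanal
Conditions: (R)-α,α-diphenylprolinol TMS ether (10 mol%), ethyl 3,4-dihydroxybenzoate (20 mol%), neat, 4 °C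
Reagents that add atoms: none
Why: Enamine-catalysed intermolecular Michael addition; the E-enamine adds to the enone on the face away from the CPh2(OTMS) group, which with the (R)-catalyst sets C-5 as R (the 5β-H of the target), and the bulky α-substituent favours high ee.

**Step 3**
Reactants: 4 (2R)-2-(2-methylbut-3-en-2-yl)-5-oxohexanal
Product: 6 (4S)-4-(2-methylbut-3-en-2-yl)cyclohex-2-en-1-one, via ketol 5 (not isolated)
Conditions: LiOH (10 mol%), i-PrOH, rt
Reagents that add atoms: none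
Why: Intramolecular aldol condensation of the methyl ketone onto the aldehyde closes ring B; the hindered C-5 centre is not touched and becomes the non-enolisable γ-carbon of the enone.

**Step 4**
Reactants: 6 (4S)-4-(2-methylbut-3-en-2-yl)cyclohex-2-en-1-one
Product: 7 {[(3R,4S)-4-(2-methylbut-3-en-2-yl)-3-(prop-2-en-1-yl)cyclohex-1-en-1-yl]oxy}trimethylsilane
Conditions: allylMgBr, CuBr·SMe2, THF, −78 °C; then 6, TMSCl, −78 → −40 °C
Reagents that add atoms: allylmagnesium bromide, C=CC[Mg]Br; chlorotrimethylsilane, C[Si](C)(C)Cl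
Why: TMSCl-promoted 1,4-addition of allylcopper puts the allyl group on C-10 (trans to the tert-alkyl group; this centre is erased in step 5) and traps the enolate regiospecifically as the C-8/C-9 silyl enol ether.

**Step 5**
Reactants: 7 {[(3R,4S)-4-(2-methylbut-3-en-2-yl)-3-(prop-2-en-1-yl)cyclohex-1-en-1-yl]oxy}trimethylsilane
Product: 10 (4R)-4-(2-methylbut-3-en-2-yl)-3-(prop-2-en-1-yl)cyclohex-2-en-1-one, via selenide 8 (not isolated), via selenoxide 9 (not isolated)
Conditions: PhSeCl, CH2Cl2, −78 °C; then pyridine, 30% H2O2, 0 °C → rt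
Reagents that add atoms: none
Why: Selenenylation of the silyl enol ether at C-9 followed by selenoxide syn-elimination (Reich–Sharpless), for which only H-10 is available, returns the enone now carrying the allyl group on C-10.

**Step 6**
Reactants: 10 (4R)-4-(2-methylbut-3-en-2-yl)-3-(prop-2-en-1-yl)cyclohex-2-en-1-one
Product: 11 {[(3S,4R)-3-methyl-4-(2-methylbut-3-en-2-yl)-3-(prop-2-en-1-yl)cyclohex-1-en-1-yl]oxy}trimethylsilane
Conditions: Me2CuLi (from MeLi, CuI), TMSCl, THF, −78 → −30 °C; Et3N, pentane work-up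
Reagents that add atoms: methyllithium (used as lithium dimethylcuprate), [Li]C; chlorotrimethylsilane, C[Si](C)(C)Cl
Why: TMSCl-accelerated cuprate conjugate addition; A(1,2) strain holds the tert-alkyl group on C-5 pseudoaxial, so methyl adds axially to C-10 from the opposite face (10-Me cis to H-5, allyl cis to the dimethylallyl group), and the C-8/C-9 enolate is trapped regiospecifically.

**Step 7**
Reactants: 11 {[(3S,4R)-3-methyl-4-(2-methylbut-3-en-2-yl)-3-(prop-2-en-1-yl)cyclohex-1-en-1-yl]oxy}trimethylsilane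
Product: 12 trimethyl{[(4aR,8aS)-5,5,8a-trimethyl-3,4,4a,5,8,8a-hexahydronaphthalen-2-yl]oxy}silane
Conditions: Grubbs II (3 mol%), CH2Cl2, 40 °C
Reagents that add atoms: none
Why: Ring-closing metathesis of the cis-disposed allyl and 1,1-dimethylallyl groups closes ring A as a cyclohexene and so fixes the cis ring fusion set in step 6; the trisubstituted silyl enol ether does not take part.

**Step 8**
Reactants: 13 (3R)-5-methoxy-3-methyl-5-oxopentanoic acid (methyl hydrogen (R)-3-methylglutarate)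
Product: 14 methyl (3R)-5-hydroxy-3-methylpentanoate
Conditions: BH3·SMe2, THF, −10 °C → rt; MeOH
Reagents that add atoms: none
Why: Borane reduces the free carboxylic acid chemoselectively in the presence of the methyl ester and leaves the stereocentre alone.

**Step 9**
Reactants: 14 methyl (3R)-5-hydroxy-3-methylpentanoate
Product: 15 methyl (3R)-5-(benzyloxy)-3-methylpentanoate
Conditions: BnOC(=NH)CCl3, TfOH (cat.), CH2Cl2–cyclohexane, 0 °C → rt
Reagents that add atoms: benzyl 2,2,2-trichloroacetimidate, N=C(OCc1ccccc1)C(Cl)(Cl)Cl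
Why: Acid-catalysed O-benzylation with the trichloroacetimidate avoids the basic conditions that would lactonise the δ-hydroxy ester.

**Step 10**
Reactants: 15 methyl (3R)-5-(benzyloxy)-3-methylpentanoate
Product: 16 (3R)-5-(benzyloxy)-3-methylpentanal
Conditions: DIBAL-H (1.1 equiv), CH2Cl2, −78 °C; aq. Rochelle salt
Reagents that add atoms: none
Why: Partial ester reduction at low temperature gives the aldehyde; the β-stereocentre cannot epimerise.

**Step 11**
Reactants: 12 trimethyl{[(4aR,8aS)-5,5,8a-trimethyl-3,4,4a,5,8,8a-hexahydronaphthalen-2-yl]oxy}silane; 16 (3R)-5-(benzyloxy)-3-methylpentanal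
Product: 17 15-(benzyloxy)-11-hydroxy-17-nor-5β-labd-2-en-8-one (9β side chain; C-11 epimers; 13-Me as in 16)
Conditions: TiCl4 (1.0 equiv), CH2Cl2, −78 °C; then H2O
Reagents that add atoms: none
Why: Intermolecular Mukaiyama aldol addition; in the cis-fused enol ether C-1 is pseudoaxial on ring B (the other half-chair would force the quaternary C-4 axial over ring B), so the activated aldehyde adds to C-9 on the convex β face anti to C-1, giving the C-9–C-11 bond cis to the 10-methyl group.

**Step 12**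
Reactants: 17 15-(benzyloxy)-11-hydroxy-17-nor-5β-labd-2-en-8-one
Product: 18 O-[15-(benzyloxy)-8-oxo-17-nor-5β-labd-2-en-11-yl] O-phenyl thiocarbonate
Conditions: PhOC(S)Cl, pyridine, DMAP (cat.), CH2Cl2, 0 °C → rt
Reagents that add atoms: O-phenyl chlorothionoformate, S=C(Cl)Oc1ccccc1
Why: Thioacylation of the secondary alcohol under weakly basic conditions that do not enolise the ketone, so C-9 keeps its configuration.

**Step 13**
Reactants: 18 O-[15-(benzyloxy)-8-oxo-17-nor-5β-labd-2-en-11-yl] O-phenyl thiocarbonate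
Product: 19 (13S)-15-(benzyloxy)-17-nor-5β-labd-2-en-8-one
Conditions: Bu3SnH (0.3 M), AIBN (cat.), toluene, 80 °C
Reagents that add atoms: none
Why: Barton–McCombie radical deoxygenation removes the C-11 oxygen under neutral conditions, so C-9 (α to the ketone) is not epimerised.

**Step 14**
Reactants: 19 (13S)-15-(benzyloxy)-17-nor-5β-labd-2-en-8-one
Product: 20 (13S)-15-(benzyloxy)-5β-labd-2-en-8α-ol
Conditions: MeLi, CeCl3, THF, −78 °C; aq. NH4Cl
Reagents that add atoms: methyllithium, [Li]C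
Why: Organocerium 1,2-addition (non-basic, so no enolisation or C-9 epimerisation); the axial α trajectory at C-8 is blocked by the syn-axial C-1 methylene on the concave face, so methyl enters equatorially from the β face and gives 8β-Me/8α-OH.

**Step 15**
Reactants: 20 (13S)-15-(benzyloxy)-5β-labd-2-en-8α-ol
Product: 21 (13S)-8α-acetoxy-15-(benzyloxy)-5β-labd-2-ene
Conditions: n-BuLi, THF, −78 °C; then Ac2O, −78 → 0 °C
Reagents that add atoms: acetic anhydride, CC(=O)OC(C)=O
Why: O-acylation of the preformed lithium alkoxide acetylates the hindered tertiary alcohol without the acid that would cause elimination.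

**Step 16**
Reactants: 21 (13S)-8α-acetoxy-15-(benzyloxy)-5β-labd-2-ene
Product: 22 (13S)-8α-acetoxy-5β-labdan-15-ol
Conditions: H2 (1 atm), 10% Pd/C, EtOAc, rt
Reagents that add atoms: none
Why: Catalytic hydrogenation saturates the disubstituted ring-A alkene and hydrogenolyses the benzyl ether in one operation; no stereocentre is formed and the tertiary acetate is inert.

**Step 17**
Reactants: 22 (13S)-8α-acetoxy-5β-labdan-15-ol
Product: 24 (13S)-8α-acetoxy-5β-labdan-15-oic acid, via aldehyde 23 (not isolated)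
Conditions: TEMPO (cat.), PhI(OAc)2 (2.2 equiv), MeCN–H2O (1:1), rt
Reagents that add atoms: water, O
Why: TEMPO/PhI(OAc)2 oxidation takes the primary alcohol through the aldehyde hydrate to the acid under near-neutral conditions that leave the tertiary acetate intact.

**Compound list**
1 | methyl 3,3-dimethylpent-4-enoate | COC(=O)CC(C)(C)C=C | starting material
2 | 3,3-dimethylpent-4-enal | O=CCC(C)(C)C=C | intermediate
3 | but-3-en-2-one (methyl vinyl ketone) | CC(=O)C=C | starting material
4 | (2R)-2-(2-methylbut-3-en-2-yl)-5-oxohexanal | CC(=O)CC[C@@H](C=O)C(C)(C)C=C | intermediate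
5 | (4R)-3-hydroxy-4-(2-methylbut-3-en-2-yl)cyclohexan-1-one (C-3 epimers) | O=C1CC[C@@H](C(O)C1)C(C)(C)C=C | intermediate
6 | (4S)-4-(2-methylbut-3-en-2-yl)cyclohex-2-en-1-one | O=C1CC[C@@H](C=C1)C(C)(C)C=C | intermediate
7 | {[(3R,4S)-4-(2-methylbut-3-en-2-yl)-3-(prop-2-en-1-yl)cyclohex-1-en-1-yl]oxy}trimethylsilane (3,4-trans) | C[Si](C)(C)OC1=C[C@H](CC=C)[C@@H](C(C)(C)C=C)CC1 | intermediate
8 | (3R,4S)-4-(2-methylbut-3-en-2-yl)-2-(phenylselanyl)-3-(prop-2-en-1-yl)cyclohexan-1-one (C-2 epimers) | O=C1CC[C@H](C(C)(C)C=C)[C@@H](CC=C)C1[Se]c1ccccc1 | intermediate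
9 | (3R,4S)-4-(2-methylbut-3-en-2-yl)-2-(phenylseleninyl)-3-(prop-2-en-1-yl)cyclohexan-1-one (C-2 and Se epimers) | O=C1CC[C@H](C(C)(C)C=C)[C@@H](CC=C)C1[Se](=O)c1ccccc1 | intermediate
10 | (4R)-4-(2-methylbut-3-en-2-yl)-3-(prop-2-en-1-yl)cyclohex-2-en-1-one | O=C1CC[C@H](C(C)(C)C=C)C(CC=C)=C1 | intermediate
11 | {[(3S,4R)-3-methyl-4-(2-methylbut-3-en-2-yl)-3-(prop-2-en-1-yl)cyclohex-1-en-1-yl]oxy}trimethylsilane (3-Me trans to the 4-substituent) | C[Si](C)(C)OC1=C[C@@](C)(CC=C)[C@@H](C(C)(C)C=C)CC1 | intermediate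
12 | trimethyl{[(4aR,8aS)-5,5,8a-trimethyl-3,4,4a,5,8,8a-hexahydronaphthalen-2-yl]oxy}silane (cis-fused) | C[Si](C)(C)OC1=C[C@@]2(C)CC=CC(C)(C)[C@H]2CC1 | intermediate
13 | (3R)-5-methoxy-3-methyl-5-oxopentanoic acid (methyl hydrogen (R)-3-methylglutarate) | COC(=O)C[C@H](C)CC(=O)O | starting material
14 | methyl (3R)-5-hydroxy-3-methylpentanoate | COC(=O)C[C@H](C)CCO | intermediate
15 | methyl (3R)-5-(benzyloxy)-3-methylpentanoate | COC(=O)C[C@H](C)CCOCc1ccccc1 | intermediate
16 | (3R)-5-(benzyloxy)-3-methylpentanal | O=CC[C@H](C)CCOCc1ccccc1 | intermediate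
17 | 15-(benzyloxy)-11-hydroxy-17-nor-5β-labd-2-en-8-one (5β-H, 10β-Me, 9β side chain, C-11 epimers) | O=C1CC[C@@H]2C(C)(C)C=CC[C@]2(C)[C@H]1C(O)C[C@H](C)CCOCc3ccccc3 | intermediate
18 | O-[15-(benzyloxy)-8-oxo-17-nor-5β-labd-2-en-11-yl] O-phenyl thiocarbonate (C-11 epimers) | O=C1CC[C@@H]2C(C)(C)C=CC[C@]2(C)[C@H]1C(OC(=S)Oc3ccccc3)C[C@H](C)CCOCc4ccccc4 | intermediate
19 | (13S)-15-(benzyloxy)-17-nor-5β-labd-2-en-8-one | O=C1CC[C@@H]2C(C)(C)C=CC[C@]2(C)[C@H]1CC[C@H](C)CCOCc3ccccc3 | intermediate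
20 | (13S)-15-(benzyloxy)-5β-labd-2-en-8α-ol (8β-Me) | O[C@]1(C)CC[C@@H]2C(C)(C)C=CC[C@]2(C)[C@H]1CC[C@H](C)CCOCc3ccccc3 | intermediate
21 | (13S)-8α-acetoxy-15-(benzyloxy)-5β-labd-2-ene | CC(=O)O[C@]1(C)CC[C@@H]2C(C)(C)C=CC[C@]2(C)[C@H]1CC[C@H](C)CCOCc3ccccc3 | intermediate
22 | (13S)-8α-acetoxy-5β-labdan-15-ol | CC(=O)O[C@]1(C)CC[C@@H]2C(C)(C)CCC[C@]2(C)[C@H]1CC[C@H](C)CCO | intermediate
23 | (13S)-8α-acetoxy-5β-labdan-15-al | CC(=O)O[C@]1(C)CC[C@@H]2C(C)(C)CCC[C@]2(C)[C@H]1CC[C@H](C)CC=O | intermediate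
24 | (13S)-8α-acetoxy-5β-labdan-15-oic acid, i.e. (3S)-5-[(1R,2R,4aR,8aS)-2-acetoxy-2,5,5,8a-tetramethyldecahydronaphthalen-1-yl]-3-methylpentanoic acid | CC(=O)O[C@]1(C)CC[C@@H]2C(C)(C)CCC[C@]2(C)[C@H]1CC[C@H](C)CC(=O)O | target

**Totals**
Total step count: 17. Longest linear sequence: 14 steps (steps 1–7 and 11–17, from 1 to 24).

**Three steps most likely to fail**

Step 2. The aldehyde's α-carbon sits next to a quaternary carbon, so enamine formation and C–C bond formation may be slow or poorly selective. The fallback sets out from 2 and comes back at 4, and sets C-5 by Enders hydrazone alkylation instead of the catalytic Michael addition. Condensation of 2 with SAMP gives the SAMP hydrazone of 3,3-dimethylpent-4-enal F1. LDA (THF, 0 °C) then 2-(2-iodoethyl)-2-methyl-1,3-dioxolane at −100 °C gives the α-alkylated (R)-hydrazone F2, the sense following the usual SAMP azaenolate model. Aqueous oxalic acid releases (2R)-2-(2-methylbut-3-en-2-yl)-4-(2-methyl-1,3-dioxolan-2-yl)butanal F3, and PPTS in wet acetone removes the dioxolane to give 4.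

Step 13. The C-11 radical is β to the C-8 ketone, so 1,2-acyl (Dowd–Beckwith) migration can compete with reduction, and the β-keto thiocarbonate 18 can eliminate to the enone. The fallback sets out from 17 and comes back at 21, and consumes the ketone before the radical step. TESOTf/2,6-lutidine gives the 11-O-triethylsilyl ether of 17 F4. MeLi/CeCl3 gives the 11-silyloxy 8α-tertiary alcohol F5, and n-BuLi/Ac2O gives the 8α-acetoxy 11-silyl ether F6. HF·pyridine gives the 8α-acetoxy 11-alcohol F7, PhOC(S)Cl/pyridine gives the 8α-acetoxy 11-O-phenyl thiocarbonate F8, and Bu3SnH/AIBN then gives 21.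

Step 14. The ketone is hindered and the facial preference is opposed by the neighbouring axial side chain, so the addition may enolise 19 or deliver methyl from the α face. The fallback sets out from 19 and comes back at 20, and delivers carbon and oxygen under thermodynamic control. Dimethylsulfoxonium methylide (Me3S(O)I, NaH, DMSO) adds reversibly and closes with the new CH2 equatorial (β) and the oxygen axial (α), giving 8α,17-epoxy-15-(benzyloxy)-5β-labd-2-ene F9. LiEt3BH opens the epoxide at the CH2 carbon to give 20.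

**Further compounds**
F1 | step 2 | (E)-N-[(2S)-2-(methoxymethyl)pyrrolidin-1-yl]-3,3-dimethylpent-4-en-1-imine (SAMP hydrazone of 2) | COC[C@@H]1CCCN1/N=C/CC(C)(C)C=C
F2 | step 2 | (E,2R)-N-[(2S)-2-(methoxymethyl)pyrrolidin-1-yl]-2-(2-methylbut-3-en-2-yl)-4-(2-methyl-1,3-dioxolan-2-yl)butan-1-imine | COC[C@@H]1CCCN1/N=C/[C@H](CCC2(C)OCCO2)C(C)(C)C=C
F3 | step 2 | (2R)-2-(2-methylbut-3-en-2-yl)-4-(2-methyl-1,3-dioxolan-2-yl)butanal | O=C[C@H](CCC1(C)OCCO1)C(C)(C)C=C
F4 | step 13 | 15-(benzyloxy)-11-(triethylsilyloxy)-17-nor-5β-labd-2-en-8-one | O=C1CC[C@@H]2C(C)(C)C=CC[C@]2(C)[C@H]1C(O[Si](CC)(CC)CC)C[C@H](C)CCOCc3ccccc3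
F5 | step 13 | 15-(benzyloxy)-11-(triethylsilyloxy)-5β-labd-2-en-8α-ol | O[C@]1(C)CC[C@@H]2C(C)(C)C=CC[C@]2(C)[C@H]1C(O[Si](CC)(CC)CC)C[C@H](C)CCOCc3ccccc3
F6 | step 13 | 8α-acetoxy-15-(benzyloxy)-11-(triethylsilyloxy)-5β-labd-2-ene | CC(=O)O[C@]1(C)CC[C@@H]2C(C)(C)C=CC[C@]2(C)[C@H]1C(O[Si](CC)(CC)CC)C[C@H](C)CCOCc3ccccc3
F7 | step 13 | 8α-acetoxy-15-(benzyloxy)-5β-labd-2-en-11-ol | CC(=O)O[C@]1(C)CC[C@@H]2C(C)(C)C=CC[C@]2(C)[C@H]1C(O)C[C@H](C)CCOCc3ccccc3
F8 | step 13 | O-[8α-acetoxy-15-(benzyloxy)-5β-labd-2-en-11-yl] O-phenyl thiocarbonate | CC(=O)O[C@]1(C)CC[C@@H]2C(C)(C)C=CC[C@]2(C)[C@H]1C(OC(=S)Oc3ccccc3)C[C@H](C)CCOCc4ccccc4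
F9 | step 14 | 8α,17-epoxy-15-(benzyloxy)-5β-labd-2-ene | O1C[C@]12CC[C@@H]3C(C)(C)C=CC[C@]3(C)[C@H]2CC[C@H](C)CCOCc4ccccc4
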